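## Numbering and conventions

Daucane numbering is used for the bicycle: C-1 (quaternary, methyl-bearing fusion carbon), C-2 and C-3 (ring CH2), C-4 (isopropyl carbinol), C-5 (fusion CH), C-6 (ester carbon), C-7 (CH2), C-8 (methyl-bearing) and C-9 (epoxide carbons), C-10 (CH2), C-11 (isopropyl CH). β is the face of the C-1 methyl group, α the opposite face.

Compound numbers used throughout: 1 farnesol; 2 farnesyl chloride; 3 farnesyl diphosphate; 4 nerolidyl diphosphate (enzyme-bound); 5 dauc-8-en-4-yl cation (enzyme-bound); 6 dauc-8-en-4β-ol; 7 dauc-8-ene-4β,6β-diol; 8 4-hydroxybenzoic acid; 9 doubly silylated 8; 10 4-(tert-butyldimethylsilyloxy)benzoic acid; 11 its acid chloride; 12 the 6-O-aroyl ester of 7; 13 its 8α,9α-epoxide; 14 the target.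

Assumption: the target is read as the (1R,4R,5S,6R,8R,9S) isomer, i.e. trans-fused (C-1 methyl β, H-5 α) with 4-OH β, 6-acyloxy β and the epoxide oxygen α.

Assumption: the enzyme-bound tertiary diphosphate 4 is drawn as (3R), the enantiomer most cisoid-closing sesquiterpene synthases use; the enzyme fold decides, and the (3S) form would serve equally.

Remark: 3 is handled as its trisammonium salt; its SMILES is written for the free acid.

## Analysis of the target

Target 14 is a daucane sesquiterpenoid: a trans-fused bicyclo[5.3.0]decane in which a cyclopentane (C-1 to C-5) shares the C-1–C-5 bond with a cycloheptane (C-1, C-5 to C-10), and whose C-6 oxygen is esterified with 8. It has six stereocentres: the quaternary C-1, the tertiary isopropyl carbinol C-4, the fusion carbon C-5, the ester carbon C-6 and the epoxide carbons C-8 and C-9. With the C-1 methyl as β, the 4-hydroxyl and the 6-acyloxy group are β, H-5 is α and the epoxide oxygen is α, so the C-6 oxygen lies 1,3-syn to the angular methyl and anti to the epoxide. The sensitive groups are the trisubstituted epoxide (opened by acid, also transannularly by the C-4 hydroxyl), the tertiary alcohol (dehydration) and the aryl ester with its free phenol (base, nucleophiles). The synthesis is hard because a quaternary centre is flanked by three contiguous stereocentres on a flexible seven-membered ring with no functional group that helps to close either ring, and because the C-6 oxygen sits on a methylene that is only homoallylic. The feature that carries the strategy is that the fifteen skeletal carbons form one unbroken head-to-tail farnesyl chain, C-10–C-9–C-8–C-7–C-6–C-5–C-1–C-2–C-3–C-4–C-11, with methyls on C-8, C-1 and C-11 where such a chain has them. Only the bonds C-1–C-10 and C-4–C-5 turn that chain into the bicycle, and the epoxide sits on what was the 2,3-double bond of the chain. All carbon of the terpenoid half is therefore present in 1.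

## Retrosynthetic reasoning

14 to 13. The last bond cut is the O–Si bond of a silyl ether on the phenol. The phenol must be masked while the acyl group is attached, and a silyl ether leaves under buffered desilylation that touches neither epoxide nor ester. The forward step only has to free the phenol.

13 to 12. The two C–O bonds of the epoxide are cut back to the C-8=C-9 alkene. The epoxide is the most acid-sensitive group of 14, so it is made as late as possible and by a neutral oxygen-transfer reagent. In 12 the β face of the alkene is flanked by the C-1 methyl and the 6β-aroyloxy group, so oxygen should arrive on the α face without a directing device.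

12 to 7 and 11. The ester is cut between O-6 and the acyl carbon, which divides the molecule into the terpenoid diol 7 and the aroyl chloride 11; 11 goes back through the acid 10 and the doubly silylated 9 to 8. Acylation precedes epoxidation because a free 6β-hydroxyl is homoallylic to the alkene and could steer an oxidant to the β face, whereas the ester adds to the shielding of that face. The forward step must distinguish the secondary C-6 hydroxyl from the tertiary C-4 hydroxyl, which sterics should do.

7 to 6. The C-6–O bond is cut to a C–H bond. C-6 is a plain methylene next to the ring fusion, and no group in 6 can hand a chemical oxidant to it (O-4 would direct to the isopropyl methyls or to C-7). The disconnection therefore only makes sense for an enzyme, a P450 monooxygenase that replaces the β hydrogen of C-6 with retention. The gain is that the cyclisation substrate needs no oxygen beyond its diphosphate.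

6 to 3. This is the key disconnection: C-1–C-10 and C-4–C-5 are cut together with the C-4–O bond, which unfolds the bicycle into the acyclic chain of 3. These are the only two skeletal bonds of 6 that a farnesyl chain does not already contain, and the C-8=C-9 bond is the 2,3-double bond of the chain. The forward reaction, a terpene-synthase cascade through the tertiary diphosphate 4 and the cation 5, must close a seven- and a five-membered ring, set C-1, C-5 and C-4 and end by hydration at C-4. It makes two rings, two C–C bonds and three stereocentres from a substrate that has none.

3 to 2 to 1. The diphosphate ester is cut at C–O back to the allylic chloride 2 and this to the commercial alcohol 1. These are two routine steps, so the uncertainty of the route is concentrated in the cyclisation.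

## Alternatives that were turned down

Alternative 1: The seven-membered ring is cut at C-7–C-8 and C-1–C-10 into a four-carbon 2-siloxydiene (C-7=C-6–C-5=C-1, the last two carbons being the double bond of a methylcyclopentene that already carries a C-4 ketal) and a three-carbon vinylcarbenoid (C-8 to C-10).
- Forward key step: a chiral dirhodium tetracarboxylate Rh2(O2CR*)4 of divalent rhodium decomposes a vinyl diazoacetate. The carbenoid cyclopropanates the enol-ether double bond (C-7–C-8 and, for the moment, C-6–C-8), and the cis-divinylcyclopropane undergoes Cope rearrangement with formation of C-1–C-10 to give the bicyclic diene A1.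
- For it: the reaction class is well established, the catalyst fixes the absolute configuration of the quaternary C-1, and oxygen is already in place at C-6 (enol ether) and C-4 (ketal), so no C–H oxidation is needed. On precedent and on the C-6 oxygen it is stronger than the chosen route.
- Against it for this target:
  - A1 carries an ester where the C-8 methyl belongs, which costs three redox steps on an allylic system that can transpose.
  - A1 has neither the isopropyl group nor the C-4 and C-5 stereocentres. C-5 would be set only by protonating an enol ether next to the quaternary carbon.
  - The resulting C-6 ketone is β,γ to the C-8=C-9 bond and can move it into conjugation, and unmasking C-4 next to C-6 creates a 1,3-dicarbonyl array at C-5.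
  - The Cope step has to form a quaternary carbon beside a spiro ketal, and the parent vinyl diazoacetate tends to cyclise to a pyrazole.
- Comparison: about four steps to the diene and ten or more after A1, against nine in all for the chosen route. The chosen route offers instead both rings, all carbons and three stereocentres in one operation with no redox correction, at the price of an enzyme that does not yet exist.

Alternative 2: The C-4–C-5 bond is disconnected by seeing the five-membered ring as a contracted six-membered ring. The carbonyl carbon of an α-chlorocyclohexanone of the menthane type becomes the exocyclic C-6 ester carbon.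
- Forward key step: methoxide ion adds to the ketone, and the ring carbon that will be C-4 migrates from the carbonyl carbon to the chloride-bearing carbon (future C-5) with loss of chloride and inversion there (quasi-Favorskii shift), giving the cyclopentane ester A2.
- For it: the 1,2-shift is stereospecific. A2 already contains C-1 (methyl, allyl), the protected C-4 carbinol with its isopropyl group, C-5, and C-6 at the ester level, so the C-6 oxygen problem is solved at the carbon stage. Everything is conventional chemistry. On precedent and on C-4 and C-6 it is stronger than the chosen route.
- Against it for this target: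
  - The chloro ketone needs a quaternary C(methyl)(allyl) carbon on one side and a silyloxy isopropyl carbon on the other, with three stereocentres set beforehand (seven or eight steps).
  - The shift needs the migrating bond antiperiplanar to C–Cl in a crowded ring and competes with epoxy-ether formation and direct substitution.
  - After A2 the seven-membered ring is still missing: ester to aldehyde, methallyl addition that must also set C-6, ring-closing metathesis, then the end-game.
- Comparison: sixteen to eighteen steps. The chosen route closes both rings at once from a commercial C15 alcohol and needs no ring contraction, but cannot match the certainty of each single step here.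

Alternative 3: One carbon (C-5) is inserted into a six-membered ring, so that C-1–C-5 and C-5–C-6 are the bonds formed. The seven-membered ring is made from the Birch-type diene A4.
- Forward key step: a dihalocarbene adds to one of the two equivalent double bonds of A4, and disrotatory opening of the dibromocyclopropane, assisted by silver ions (Ag+), with capture of water gives the bromocycloheptadienol A3.
- For it: three cheap steps give a seven-membered ring that already carries both ring methyls (on C-1 and C-8), the C-8=C-9 bond, the C-6 oxygen and a vinyl bromide at C-5 as a handle. On cost and on the C-6 oxygen it is clearly stronger.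
- Against it for this target:
  - A3 is racemic, and its only stereocentre (C-6) would have to be resolved.
  - The hard part is untouched: the quaternary C-1, the C-4 carbinol and a trans-fused cyclopentane annulation across the tetrasubstituted C-1=C-5 vinyl bromide.
  - The skipped diene with its doubly allylic C-10 is prone to isomerise.
- Comparison: at least twelve further steps with stereocontrol yet to be invented. The chosen route sets C-1, C-4 and C-5 in the step that builds the skeleton, and takes its absolute configuration from the enzyme instead of a resolution.

Key step: step 3

## Route

Step 1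
Reactants: 1 (2E,6E)-farnesol
Product: 2 (2E,6E)-farnesyl chloride
Conditions: NCS, Me2S, CH2Cl2, −40 → 0 °C
Reagents that add atoms: N-chlorosuccinimide, SMILES O=C1CCC(=O)N1Cl
Why: Corey–Kim chlorination; the alkoxysulfonium salt of the primary allylic alcohol is displaced by chloride at C-1 without allylic transposition, so both (E) double bonds are kept. The chloride is used without chromatography.

Step 2
Reactants: 2 (2E,6E)-farnesyl chloride
Product: 3 (2E,6E)-farnesyl diphosphate
Conditions: (Bu4N)3HP2O7, MeCN, rt; then cation exchange (NH4+ form), aq. NH4HCO3/i-PrOH; cellulose chromatography
Reagents that add atoms: tris(tetrabutylammonium) hydrogen diphosphate, SMILES CCCC[N+](CCCC)(CCCC)CCCC.CCCC[N+](CCCC)(CCCC)CCCC.CCCC[N+](CCCC)(CCCC)CCCC.OP(=O)([O-])OP(=O)([O-])[O-]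
Why: SN2 displacement of the primary allylic chloride by the diphosphate anion in a dipolar aprotic solvent is the standard route to allylic diphosphates. Exchange to the ammonium form gives the water-soluble salt an enzyme accepts.

Step 3
Reactants: 3 (2E,6E)-farnesyl diphosphate
Product: 6 (1R,4R,5R)-dauc-8-en-4-ol, via nerolidyl diphosphate 4 (not isolated), via dauc-8-en-4-yl cation 5 (not isolated)
Conditions: recombinant class-one sesquiterpene synthase (daucenol cyclase, to be found in Ferula or evolved from a daucane cyclase), MgCl2, HEPES pH 7.5, 30 °C, pentane overlay
Reagents that add atoms: water, SMILES O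
Why: Proposed new method: enzyme-bound Mg2+ ionises 3 and the diphosphate returns to C-3 of the chain to give the tertiary allylic ester 4, whose cisoid rotamer ionises again to an allyl cation that can reach the central double bond. That double bond attacks through its methyl-bearing carbon (C-1–C-10, seven-membered ring, endo with respect to the attacking alkene) while the terminal double bond adds to its other carbon (C-4–C-5, five-membered ring, 5-exo with respect to the terminal alkene), so that no free secondary cation arises at C-5 and the charge arrives at C-11. A 1,2-hydride shift from C-4 to C-11 gives the tertiary cation 5, and a water molecule held by the enzyme adds to C-4 to release 6. The closest known reaction type is the class-one terpene-synthase cyclisation of 3 to carotol and other daucanes, together with hydroxylating sesquiterpene cyclases (germacradien-4-ol, epi-cubenol, cedrol and patchoulol synthases) that quench a tertiary cation with bound water; a cyclase that combines the daucane fold, this hydride shift and hydration at C-4 has not been described. C-1 and C-5: the two new bonds add antiperiplanar across the (6E) double bond of the chain, which by itself places the C-1 methyl and H-5 trans on the ring fusion, and the fold of the chain in the active site decides only which enantiomer forms. C-4: the cation is planar and its β face, syn to the C-1 methyl, is the more hindered one, so β hydration must be imposed by the position of the bound water. The step needs closure of the seven-membered ring in preference to the six-membered (bisabolyl) and ten-membered (germacryl) alternatives and hydration in preference to proton loss; the substrate has no stereocentre and secures none of this, so these selectivities rest on the template, while the chain supplies the (E) geometries and all fifteen carbons in their final places.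

Step 4
Reactants: 6 (1R,4R,5R)-dauc-8-en-4-ol
Product: 7 (1R,4R,5S,6R)-dauc-8-ene-4,6-diol
Conditions: CYP102A1 (P450 BM3) variant selected from an active-site library, NADP+ (cat.), D-glucose, glucose dehydrogenase, air, phosphate buffer pH 8.0, 2% DMSO, 25 °C
Reagents that add atoms: dioxygen, SMILES O=O
Why: Proposed new method: the ferryl oxidant of the P450 abstracts the β hydrogen of the C-6 methylene and returns hydroxyl to the same face (radical rebound, retention), a site and face that only the binding pocket can impose because C-7, C-10 and the C-8 methyl are allylic and the C-8=C-9 bond is open to epoxidation; the closest known reaction type is the site-selective hydroxylation of non-activated ring methylenes of sesqui- and diterpenoids by engineered CYP102A1 variants and by plant sesquiterpenoid hydroxylases, and a variant for this position of a daucane has to be found by screening.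

Step 5
Reactants: 8 4-hydroxybenzoic acid
Product: 10 4-(tert-butyldimethylsilyloxy)benzoic acid, via bis-silyl derivative 9 (not isolated)
Conditions: TBSCl (2.3 equiv), imidazole, DMF, rt; then AcOH–THF–H2O, rt
Reagents that add atoms: tert-butyldimethylsilyl chloride, SMILES CC(C)(C)[Si](C)(C)Cl
Why: Exhaustive silylation gives the silyl ester/silyl ether 9; the silyl ester is far more labile than the aryl silyl ether and is hydrolysed selectively by aqueous acetic acid.

Step 6
Reactants: 10 4-(tert-butyldimethylsilyloxy)benzoic acid
Product: 11 4-(tert-butyldimethylsilyloxy)benzoyl chloride
Conditions: (COCl)2, DMF (cat.), CH2Cl2, 0 °C → rt; evaporated and used crude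
Reagents that add atoms: oxalyl chloride, SMILES O=C(Cl)C(=O)Cl
Why: Acid chloride formation through the Vilsmeier-type chloroiminium catalyst; the conditions are anhydrous and brief, which the aryl silyl ether tolerates.

Step 7
Reactants: 7 (1R,4R,5S,6R)-dauc-8-ene-4,6-diol and 11 4-(tert-butyldimethylsilyloxy)benzoyl chloride
Product: 12 (1R,4R,5S,6R)-4-hydroxydauc-8-en-6-yl 4-(tert-butyldimethylsilyloxy)benzoate
Conditions: DMAP, Et3N, CH2Cl2, 0 → 40 °C
Reagents that add atoms: none
Why: DMAP-catalysed acyl transfer (acylpyridinium) to the secondary C-6 hydroxyl; the tertiary C-4 hydroxyl, flanked by the isopropyl group and the ring fusion, should not react, and no stereocentre is touched. The 6β-hydroxyl is 1,3-syn to the C-1 methyl and hydrogen-bonded to O-4, hence excess 11 and gentle warming.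

Step 8
Reactants: 12 (1R,4R,5S,6R)-4-hydroxydauc-8-en-6-yl 4-(tert-butyldimethylsilyloxy)benzoate
Product: 13 (1R,4R,5S,6R,8R,9S)-8,9-epoxy-4-hydroxydaucan-6-yl 4-(tert-butyldimethylsilyloxy)benzoate
Conditions: dimethyldioxirane, acetone, 0 °C
Reagents that add atoms: dimethyldioxirane, SMILES CC1(C)OO1
Why: Electrophilic oxygen transfer to the trisubstituted C-8=C-9 bond under neutral conditions, so that no acid is present to open the epoxide or to trigger transannular attack by the C-4 hydroxyl. The β face is shielded by the axial C-1 methyl near C-9 and by the 6β-aroyloxy group near C-8, so oxygen should arrive on the α face and set C-8 (R) and C-9 (S).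

Step 9
Reactants: 13 (1R,4R,5S,6R,8R,9S)-8,9-epoxy-4-hydroxydaucan-6-yl 4-(tert-butyldimethylsilyloxy)benzoate
Product: 14 (1R,4R,5S,6R,8R,9S)-8,9-epoxy-4-hydroxydaucan-6-yl 4-hydroxybenzoate
Conditions: Bu4NF, AcOH, THF, 0 °C
Reagents that add atoms: none
Why: Fluoride cleaves the aryl silyl ether (strong Si–F bond, good phenoxide leaving group); acetic acid buffers the phenoxide so that the ester neither migrates nor cleaves and the epoxide stays closed.

## Compound list

1 | (2E,6E)-farnesol | CC(C)=CCC/C(C)=C/CC/C(C)=C/CO | starting material
2 | (2E,6E)-farnesyl chloride, (2E,6E)-1-chloro-3,7,11-trimethyldodeca-2,6,10-triene | CC(C)=CCC/C(C)=C/CC/C(C)=C/CCl | intermediate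
3 | (2E,6E)-farnesyl diphosphate (handled as trisammonium salt, SMILES of the free acid) | CC(C)=CCC/C(C)=C/CC/C(C)=C/COP(=O)(O)OP(=O)(O)O | intermediate
4 | (3R,6E)-nerolidyl diphosphate, (3R,6E)-3,7,11-trimethyldodeca-1,6,10-trien-3-yl diphosphate (enzyme-bound, not isolated) | CC(C)=CCC/C(C)=C/CC[C@@](C)(OP(=O)(O)OP(=O)(O)O)C=C | intermediate
5 | dauc-8-en-4-yl cation, C-1 methyl β and H-5 α (enzyme-bound, not isolated) | CC(C)[C+]1CC[C@]2(C)CC=C(C)CC[C@H]21 | intermediate
6 | (1R,4R,5R)-dauc-8-en-4-ol, trans-fused, 4β-hydroxy | CC(C)[C@]1(O)CC[C@]2(C)CC=C(C)CC[C@H]21 | intermediate
7 | (1R,4R,5S,6R)-dauc-8-ene-4,6-diol, trans-fused, 4β,6β-diol | CC(C)[C@]1(O)CC[C@]2(C)CC=C(C)C[C@@H](O)[C@H]21 | intermediate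
8 | 4-hydroxybenzoic acid | OC(=O)c1ccc(O)cc1 | starting material
9 | tert-butyldimethylsilyl 4-(tert-butyldimethylsilyloxy)benzoate (not isolated) | CC(C)(C)[Si](C)(C)OC(=O)c1ccc(O[Si](C)(C)C(C)(C)C)cc1 | intermediate
10 | 4-(tert-butyldimethylsilyloxy)benzoic acid | OC(=O)c1ccc(O[Si](C)(C)C(C)(C)C)cc1 | intermediate
11 | 4-(tert-butyldimethylsilyloxy)benzoyl chloride | O=C(Cl)c1ccc(O[Si](C)(C)C(C)(C)C)cc1 | intermediate
12 | (1R,4R,5S,6R)-4-hydroxydauc-8-en-6-yl 4-(tert-butyldimethylsilyloxy)benzoate, 4β-hydroxy, 6β-acyloxy | CC(C)[C@]1(O)CC[C@]2(C)CC=C(C)C[C@@H](OC(=O)c3ccc(O[Si](C)(C)C(C)(C)C)cc3)[C@H]21 | intermediate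
13 | (1R,4R,5S,6R,8R,9S)-8,9-epoxy-4-hydroxydaucan-6-yl 4-(tert-butyldimethylsilyloxy)benzoate, 8α,9α-epoxide | CC(C)[C@]1(O)CC[C@]2(C)C[C@@H]3O[C@]3(C)C[C@@H](OC(=O)c3ccc(O[Si](C)(C)C(C)(C)C)cc3)[C@H]21 | intermediate
14 | (1R,4R,5S,6R,8R,9S)-8,9-epoxy-4-hydroxydaucan-6-yl 4-hydroxybenzoate, trans-fused, 4β-hydroxy, 6β-acyloxy, 8α,9α-epoxide | CC(C)[C@]1(O)CC[C@]2(C)C[C@@H]3O[C@]3(C)C[C@@H](OC(=O)c3ccc(O)cc3)[C@H]21 | target

## Step count and least certain steps

Total step count: 9. Longest linear sequence: 7 steps (steps 1, 2, 3, 4, 7, 8 and 9 from 1); the acyl donor 11 is made from 8 in two steps (5 and 6) and joins at step 7.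

Step 3 (key step, proposed new method). The terminating events are most likely to go astray: proton loss from the C-11 or C-4 cation, hydration at C-11 before the hydride shift, closure to a six-membered ring, or hydration on the α face of C-4. Nothing in the chain enforces the wanted course, and an enzyme that does has yet to be found or evolved.

Fallback (known chemistry only). No abiotic reaction is known that folds the chain of 1, 2 or 3 into a daucane, so this fallback cannot branch from a numbered intermediate. It replaces 1–6, sets out from commercial 3-ethoxycyclopent-2-en-1-one F1 and comes back to the route at 7.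
- Addition of allylmagnesium bromide to F1 and acidic work-up (Stork–Danheiser enone transposition) give 3-allylcyclopent-2-en-1-one F2.
- Copper-catalysed enantioselective conjugate addition of AlMe3 (Cu(OTf)2, chiral sulfonate-bearing N-heterocyclic carbene ligand, THF, −78 °C) sets the quaternary C-1. The aluminium enolate is trapped with Me3SiOTf as the (R)-silyl enol ether F3, which fixes the enolate on the hindered side.
- The side-chain electrophile 4,4-dimethoxy-2-methylbut-1-ene F4 is made from methallylmagnesium chloride and trimethyl orthoformate. Its Me3SiOTf-catalysed Mukaiyama aldol-type addition to F3 (CH2Cl2, −78 °C) gives the β-methoxy ketone F5 as a diastereomer mixture that does not matter.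
- Ring-closing metathesis of the allyl and methallyl groups of F5 (second-generation Hoveyda–Grubbs catalyst, toluene, 60 °C) closes the seven-membered ring with the trisubstituted C-8=C-9 bond, giving the bicyclic methoxy ketone F6.
- Elimination of methanol (DBU, CH2Cl2, 0 °C; E1cB) converges all diastereomers on the dienone F7, whose only stereocentre is C-1.
- Isopropylcerium dichloride (i-PrMgCl, CeCl3, THF, −78 °C) should add 1,2 to F7 from the α face, opposite the angular methyl, to give the dienol F8 with the 4β-hydroxyl.
- F8 is 6 with a C-5=C-6 double bond in place of two hydrogens. The two operations set out under step 4 below carry it to 7 and fix C-5 and C-6 under control of the ring.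

The weak point is the doubly allylic C-7 methylene of F7, which could let the C-8=C-9 bond move into conjugation under base, so the elimination and the cerium addition are run cold and short.

Step 4 (proposed new method). Site selectivity is most likely to fail: hydroxylation at the allylic C-7, C-10 or C-8 methyl positions, epoxidation of the C-8=C-9 bond, or hydroxylation on the α face of C-6. These positions have weaker C–H bonds or a reactive π bond, and only the pocket of a variant still to be found can override that.

Fallback (known chemistry only). No known reagent oxygenates C-6 of 6 selectively, since an oxidant tethered to O-4 would reach the isopropyl methyls or C-7 instead. The fallback therefore does not set out from 6. It sets out from the dienol F8 of the fallback to step 3 and comes back at 7.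
- VO(acac)2 and t-BuOOH (CH2Cl2, 0 °C) should epoxidise only the allylic C-5=C-6 bond, on the β face to which the vanadium-bound O-4 delivers oxygen, to give the epoxy alcohol F9.
- Cp2TiCl (from Cp2TiCl2 and Zn, THF; trivalent titanium) with 1,4-cyclohexadiene opens F9 homolytically at the C-5–O bond to the tertiary C-5 radical. This should take up hydrogen on the α face, away from the C-1 methyl and the two titanium-bound β oxygens, to give the trans-fused 4β,6β-diol 7.

Step 7. Acyl transfer may be slow, because the 6β-hydroxyl is 1,3-syn to the C-1 methyl and hydrogen-bonded to O-4; prolonged heating with excess 11 would then invite loss of the silyl group or dehydration at C-4.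

Fallback. The alcohol is activated instead of the acyl donor; the sequence sets out from 7 and 10 and comes back at 12.
- 10 is converted with 1,1′-carbonyldiimidazole into the N-acylimidazole F10.
- 7 is deprotonated at the more acidic secondary hydroxyl with LiN(SiMe3)2 (1 equiv, THF, −78 °C), and the lithium alkoxide is acylated by F10.
- An acyl group that strays to O-4 should return to the less hindered O-6 under the same alkoxide conditions.

Step 8. Poor facial selectivity is the likeliest failure: if the seven-membered ring adopts a conformer that exposes the β face, oxygen transfer could occur there.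

Fallback. A two-step halohydrin route inverts the facial outcome; it sets out from 12 and comes back at 13.
- N-Bromosuccinimide in aqueous THF (0 °C) forms the bromonium ion on the face that direct oxygen transfer preferred (β in this scenario).
- Water opens it at the tertiary C-8 from the α face to give the bromohydrin F11 (9β-bromo, 8α-hydroxy).
- Ag2O (THF) closes the 8α,9α-epoxide by backside displacement of bromide.

## Further compounds

F1 | step 3 | 3-ethoxycyclopent-2-en-1-one | CCOC1=CC(=O)CC1
F2 | step 3 | 3-allylcyclopent-2-en-1-one | C=CCC1=CC(=O)CC1
F3 | step 3 | (R)-trimethyl[(3-methyl-3-(prop-2-en-1-yl)cyclopent-1-en-1-yl)oxy]silane | C=CC[C@@]1(C)CCC(O[Si](C)(C)C)=C1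
F4 | step 3 | 4,4-dimethoxy-2-methylbut-1-ene | COC(CC(C)=C)OC
F5 | step 3 | (3R)-3-allyl-2-(1-methoxy-3-methylbut-3-en-1-yl)-3-methylcyclopentan-1-one, mixture of diastereomers at C-2 and C-1′ | C=CC[C@@]1(C)CCC(=O)C1C(OC)CC(C)=C
F6 | step 3 | (1R)-6-methoxy-11,12,13-trinordauc-8-en-4-one, mixture of diastereomers at C-5 and C-6 | O=C1CC[C@]2(C)CC=C(C)CC(OC)C21
F7 | step 3 | (1R)-11,12,13-trinordauca-5,8-dien-4-one | O=C1CC[C@]2(C)CC=C(C)CC=C21
F8 | step 3 | (1R,4R)-dauca-5,8-dien-4-ol, 4β-hydroxy | CC(C)[C@]1(O)CC[C@]2(C)CC=C(C)CC=C21
F9 | step 4 | (1R,4R,5S,6R)-5,6-epoxydauc-8-en-4-ol, 5β,6β-epoxide, 4β-hydroxy | CC(C)[C@]1(O)CC[C@]2(C)CC=C(C)C[C@H]3O[C@@]312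
F10 | step 7 | 1-[4-(tert-butyldimethylsilyloxy)benzoyl]imidazole | O=C(c1ccc(O[Si](C)(C)C(C)(C)C)cc1)n1ccnc1
F11 | step 8 | 9β-bromo-4β,8α-dihydroxy-trans-daucan-6β-yl 4-(tert-butyldimethylsilyloxy)benzoate | CC(C)[C@]1(O)CC[C@]2(C)C[C@@H](Br)[C@](C)(O)C[C@@H](OC(=O)c3ccc(O[Si](C)(C)C(C)(C)C)cc3)[C@H]21
A1 | alternative 1 | methyl (1R)-6-(tert-butyldimethylsilyloxy)-4,4-ethylenedioxy-11,12,13-trinordauca-5,8-dien-14-oate | C[C@]12CCC3(OCCO3)C1=C(O[Si](C)(C)C(C)(C)C)CC(C(=O)OC)=CC2
A2 | alternative 2 | methyl (1R,2R,5R)-2-allyl-5-isopropyl-2-methyl-5-(triethylsilyloxy)cyclopentane-1-carboxylate | CC(C)[C@]1(O[Si](CC)(CC)CC)CC[C@](C)(CC=C)[C@H]1C(=O)OC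
A3 | alternative 3 | rac-2-bromo-3,6-dimethylcyclohepta-2,5-dien-1-ol | CC1=CCC(C)=C(Br)C(O)C1
A4 | alternative 3 | 1,4-dimethylcyclohexa-1,4-diene | CC1=CCC(C)=CC1
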